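## The problem

The target is a linear chain of three 2-aryl-2,3-dihydrobenzofurans. C3 of unit A is bonded to C4 of unit B, and C3 of unit B to C4 of unit C. Each unit carries a 6-hydroxyl and a 2-(4-hydroxyphenyl) group; unit A also carries an (E)-3,4-dihydroxystyryl group at C4 and unit C a 3,5-dihydroxyphenyl group at C3. Both bonds between units join a secondary benzylic carbon to an aryl carbon that has a ring substituent in the ortho position, so they are poor candidates for cross-coupling. There are six stereocentres in three trans pairs: 2R,3R in unit A, 2S,3S in unit B, 2R,3R in unit C. The pairs are insulated from each other by benzo rings, so no unit can be relied on to control the next. Within a unit, C3 does control C2, because the benzylic C2–O bond next to a 4-oxyphenyl group ionises reversibly and recloses trans. The task therefore reduces to three absolute settings, one per unit. The ten phenols, the stilbene and the three acid-labile furan rings rule out harsh conditions. In particular, the 4-styryl group of unit A sits next to the nucleophilic C5 of unit B, an arrangement that closes a seven-membered carbocycle under strong acid, so the phenol protecting groups must come off cold. The key step rests on the benzo ring of unit C: C4 carries C3 of unit B, C3a carries the carbon that becomes C3 of unit C, and C7a and C6 carry oxygen. That pattern maps onto an alkynyl ketone (alkyne carbons become C4 and C3a) plus a 1,1,3-trioxygenated butadiene (C7a, C7, C6, C5). The benzo ring of unit B has the same pattern.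

## Retrosynthesis

**Global deprotection.** Target 37 is traced to its deca-O-benzyl ether 36 by cutting ten O–benzyl bonds. Benzyl is preferred to methyl because it is removed by BCl3 with a cation scavenger at −78 °C, whereas exhaustive demethylation needs BBr3 at room temperature, where the styryl unit A is expected to carbocyclise. Hydrogenolysis is excluded by the stilbene. The forward step must leave three 2-aryl-dihydrofuran rings and the alkene intact.

**Furan ring of unit C.** The C2–C3 bond of unit C in 36 is cut. This leads through the cis isomer 35 to diaryldiazomethane 34, hydrazone 33 and ketone 32, whose 4-(benzyloxy)benzyl ether supplies C2 and the 2-aryl group. Carbene insertion into the ether C–H bond is preferred to any C3–aryl coupling because the catalyst sets C3 and the hindered C3–aryl bond never has to be made. The insertion gives the cis ring, so the forward route needs an acid equilibration at C2 (35 to 36).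

**Benzo ring of unit C (key disconnection).** Ketone 32 comes by two alkylations (via 31) from resorcinol ketone 30. The C4–C5 and C3a–C7a bonds of 30 are cut to give ynone 28 and diene 14. This removes a whole arene and leaves the crowded C3 of unit B attached only to a linear alkyne. The bis-silyl diene is chosen so that both oxygens emerge as free phenols, which are told apart by the hydrogen bond to the ketone. No Lewis-acid dealkylation is then needed beside the styryl unit.

**Ynone.** Ynone 28 is cut at the acyl–alkyne bond into terminal alkyne 25 and acid chloride 27 (from acid 26). Alkyne 25 goes back through aldehyde 24 to trans ester 23. The forward steps must not epimerise or open the ring at C3; the trans arrangement is the stable one and the alkyne, once formed, is fixed.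

**Unit B.** Ester 23 is the C3 epimer of cis ester 22, whose C2–C3 bond is cut to give aryl diazoacetate 21. This comes from keto ester 19, and 19 from resorcinol 16 via 17 and benzyl chloride 18. Resorcinol 16 is cut, exactly as 30 was, into alkynyl keto ester 11 and diene 14. The benzo ring of unit B is thus grown on C3 of unit A by the same cycloaddition, which settles its substitution pattern without any selective aromatic substitution. The insertion must deliver 2S at C2 under catalyst control next to the stereocentres of unit A.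

**Unit A.** Keto ester 11 comes from alkyne 10, aldehyde 9 and ester 8. Ester 8 is cut at the aryl–vinyl bond into triflate 5 and styrene 7 (from aldehyde 6). Triflate 5 is the ring-contraction product of the 2R flavanone 4, obtained by resolution of racemic 3, which is made from naringenin 1 via 2. Diene 14 comes from methyl acetoacetate 12 via 13. Naringenin already holds the 2-aryl group, the ring oxygen and the resorcinol oxygens, and its 5-hydroxyl becomes the styryl handle.

## Roads not taken

**Alternative 1:** Every furan ring would be cut at C3–C3a and traced to a flavanone. The forward key step is the ring contraction used here for 4, run on the methyl ether analogue: PhI(OAc)2 and H2SO4 in trimethyl orthoformate move the aryl carbon from the carbonyl carbon to C3 and give the trans ester triflate A1.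
- Merits: three near-identical building blocks from naringenin 1, each in few steps and each with C2 fixed from the flavanone; both enantiomers come from one resolution.
- Weak points: the three esters must then become three C3–aryl bonds. Two of these are couplings of a secondary benzylic carbon with an ortho-substituted aryl triflate, the most hindered bonds in the molecule, and at the coupling C3 is controlled only by the trans preference. Unit C would also carry a triflate it does not need.
- Comparison: this road is shorter and more convergent on paper, and the chosen plan takes over its ring contraction for unit A (step 4), where an ester at C3 is exactly what is wanted. Against the convergence, the chosen plan never makes a hindered C3–aryl bond by coupling: the aryl ring is grown on the C3 substituent.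

**Alternative 2:** Both outer C2–C3 bonds would be cut together. In the forward step a twofold diazo decomposition with Rh2(R-PTAD)4 (or its mirror image) inserts two diaryl carbenes into two 4-methoxybenzyl ether C–H bonds and gives A2, with both outer rings cis and a silyloxymethyl placeholder for the styryl group.
- Merits: two rings and both outer C3 centres in one catalyst-controlled operation; a short endgame.
- Weak points: the carbene carbon for unit A lies between two ortho-substituted aryl rings, three ortho substituents in all, so both hydrazone formation and insertion are doubtful. One catalyst must serve two sites whose preferred senses need not agree. Both new rings are cis, so two acid equilibrations follow, and the stilbene must still be built from the placeholder. The central ring with two different flanking aryl ketones has to be assembled with full regiocontrol first.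
- Comparison: if the double insertion worked, this road would save several steps. The chosen plan uses the same insertion once, at the less hindered ketone, and gains certainty about the substitution pattern by building the benzo rings of units B and C from alkynes.

**Alternative 3:** The three C2–aryl bonds would be cut. Three carboxyl groups at the C2 positions would be exchanged for 4-methoxyphenyl groups from 4-bromoanisole A4 under Ir[dF(CF3)ppy]2(dtbbpy)PF6, NiCl2(dme) and visible light, giving A3, which has a chloride where the styryl group belongs.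
- Merits: the three identical aryl groups arrive last and trans to the C3 substituent by radical capture, so no acid equilibration is needed; the C3 centres would come from well-developed conjugate additions.
- Weak points: three radical captures on one molecule multiply their losses. C2 is controlled only by the substrate. The chloride must survive the nickel catalysis and then be turned into the stilbene before a global demethylation that the styryl unit is unlikely to tolerate. The hindered C3–aryl bonds are only moved to an earlier stage.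
- Comparison: at C2 this road is better, since it needs no catalyst and no epimerisation there. The chosen plan sets against it that each ring closure fixes C2 and C3 together and that no threefold coupling is required.

Key step: step 22

## Route

Assumption: the sense of induction of the transfer-hydrogenation catalyst and of the dirhodium catalyst of step 26 is taken from the simpler substrates on which they are established; if one proves reversed here, its mirror image is used.

Abbreviations in names: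
- A = the (2R,3R)-6-(benzyloxy)-2-[4-(benzyloxy)phenyl]-4-{(E)-2-[3,4-bis(benzyloxy)phenyl]ethenyl}-2,3-dihydro-1-benzofuran-3-yl group (compound 8 without its ester).
- B = the (2S,3S)-6-(benzyloxy)-2-[4-(benzyloxy)phenyl]-4-A-2,3-dihydro-1-benzofuran-3-yl group (compound 23 without its ester).

Step 1
Reactants: 1 (±)-naringenin
Product: 2 rac-7-(benzyloxy)-2-[4-(benzyloxy)phenyl]-5-hydroxychroman-4-one
Conditions: BnBr (2.1 equiv), K2CO3, acetone, reflux
Reagents that add atoms: benzyl bromide, BrCc1ccccc1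
Why: Williamson etherification; the 5-hydroxyl is hydrogen-bonded to the ketone and stays free, so only the 7- and 4'-phenols react. Reversible opening of the pyranone by base is harmless because the material is racemic.

Step 2
Reactants: 2 rac-7-(benzyloxy)-2-[4-(benzyloxy)phenyl]-5-hydroxychroman-4-one
Product: 3 rac-7-(benzyloxy)-2-[4-(benzyloxy)phenyl]-4-oxochroman-5-yl trifluoromethanesulfonate
Conditions: Tf2O, pyridine, CH2Cl2, 0 °C
Reagents that add atoms: trifluoromethanesulfonic anhydride, O=S(=O)(OS(=O)(=O)C(F)(F)F)C(F)(F)F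
Why: O-sulfonylation of the chelated phenol; the triflate masks O5 during the oxidation of step 4 and is the later handle for the styryl group.

Step 3
Reactants: 3 rac-7-(benzyloxy)-2-[4-(benzyloxy)phenyl]-4-oxochroman-5-yl trifluoromethanesulfonate
Product: 4 (2R)-7-(benzyloxy)-2-[4-(benzyloxy)phenyl]-4-oxochroman-5-yl trifluoromethanesulfonate
Conditions: RuCl(p-cymene)[(S,S)-TsDPEN] (1 mol%), HCO2H/Et3N (5:2), EtOAc, rt, stopped just past half conversion
Reagents that add atoms: none
Why: Kinetic resolution by asymmetric transfer hydrogenation, established for racemic flavanones: the catalyst should reduce the 2S ketone to the cis (2S,4S) alcohol and leave the 2R ketone, which is separated by chromatography. No stereocentre is formed in 4; its C2 is selected.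

Step 4
Reactants: 4 (2R)-7-(benzyloxy)-2-[4-(benzyloxy)phenyl]-4-oxochroman-5-yl trifluoromethanesulfonate
Product: 5 methyl (2R,3R)-6-(benzyloxy)-2-[4-(benzyloxy)phenyl]-4-(trifluoromethylsulfonyloxy)-2,3-dihydro-1-benzofuran-3-carboxylate
Conditions: PhI(OAc)2 (1.5 equiv), H2SO4 (cat.), HC(OMe)3, rt; aqueous work-up
Reagents that add atoms: trimethyl orthoformate, COC(OC)OC; water, O
Why: Oxidative ring contraction of a flavanone with trivalent iodine: the enol ether is iodinated at C3, methanol adds at C4, and the aryl carbon C4a shifts from C4 to C3 as iodobenzene leaves. C2 is untouched and stays R; the new C3 centre forms trans to the 2-aryl group (anti migration, and the stable arrangement), giving the 2R,3R ester.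

Step 5
Reactants: 6 3,4-bis(benzyloxy)benzaldehyde
Product: 7 1,2-bis(benzyloxy)-4-ethenylbenzene
Conditions: Ph3PCH3Br, KOt-Bu, THF, 0 °C to rt
Reagents that add atoms: methyltriphenylphosphonium bromide, C[P+](c1ccccc1)(c1ccccc1)c1ccccc1.[Br-]
Why: Wittig methylenation of an aromatic aldehyde.

Step 6
Reactants: 5 methyl (2R,3R)-6-(benzyloxy)-2-[4-(benzyloxy)phenyl]-4-(trifluoromethylsulfonyloxy)-2,3-dihydro-1-benzofuran-3-carboxylate; 7 1,2-bis(benzyloxy)-4-ethenylbenzene
Product: 8 methyl (2R,3R)-6-(benzyloxy)-2-[4-(benzyloxy)phenyl]-4-{(E)-2-[3,4-bis(benzyloxy)phenyl]ethenyl}-2,3-dihydro-1-benzofuran-3-carboxylate (A–CO2Me)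
Conditions: PdCl2(PPh3)2 (5 mol%), LiCl, Et3N, DMF, 100 °C
Reagents that add atoms: none
Why: Heck reaction of an aryl triflate with a styrene; chloride keeps the neutral pathway, which gives the linear E-stilbene. C3 is alpha to the ester but already has the stable trans configuration.

Step 7
Reactants: 8 A–CO2Me
Product: 9 A–CHO, the (2R,3R)-3-carbaldehyde
Conditions: i-Bu2AlH (1.15 equiv), CH2Cl2, −78 °C; MeOH, then aq. potassium sodium tartrate
Reagents that add atoms: none
Why: Partial reduction of an ester; the tetrahedral aluminium hemiacetal, held by chelation to the ring oxygen, survives until the cold quench. The crude aldehyde is used at once to limit enolisation.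

Step 8
Reactants: 9 A–CHO
Product: 10 A–C≡CH, the (2R,3R)-3-ethynyl compound
Conditions: dimethyl (1-diazo-2-oxopropyl)phosphonate, K2CO3, MeOH, 0 °C to rt
Reagents that add atoms: dimethyl (1-diazo-2-oxopropyl)phosphonate, COP(=O)(OC)C(=[N+]=[N-])C(C)=O
Why: Seyferth–Gilbert homologation. Enolisation of the aldehyde can only return the stable trans isomer, and the alkyne formed is no longer epimerisable.

Step 9
Reactants: 10 A–C≡CH
Product: 11 methyl 4-A-2-oxobut-3-ynoate
Conditions: ClCOCO2Me (1.5 equiv), CuI (5 mol%), Et3N, THF, 0 °C to rt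
Reagents that add atoms: methyl chlorooxoacetate, COC(=O)C(=O)Cl
Why: Copper acetylide acylation with an acid chloride, a standard route to alkynyl keto esters; no strong base touches the propargylic centre.

Step 10
Reactants: 12 methyl acetoacetate
Product: 13 methyl 3-(trimethylsilyloxy)but-2-enoate (E/Z mixture)
Conditions: Me3SiCl, Et3N, hexane, rt
Reagents that add atoms: chlorotrimethylsilane, C[Si](C)(C)Cl
Why: O-silylation of the enol of a beta-keto ester; the alkene geometry is lost in the next step.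

Step 11
Reactants: 13 methyl 3-(trimethylsilyloxy)but-2-enoate
Product: 14 1-methoxy-1,3-bis(trimethylsilyloxy)buta-1,3-diene
Conditions: LiN(i-Pr)2, THF, −78 °C; Me3SiCl
Reagents that add atoms: chlorotrimethylsilane, C[Si](C)(C)Cl
Why: Kinetic gamma-deprotonation of the silyloxy crotonate and O-silylation of the dienolate, the standard preparation of this diene; the ketene acetal geometry is of no consequence.

Step 12
Reactants: 11 methyl 4-A-2-oxobut-3-ynoate; 14 1-methoxy-1,3-bis(trimethylsilyloxy)buta-1,3-diene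
Product: 16 methyl 2-(2,4-dihydroxy-6-A-phenyl)-2-oxoacetate, via cyclohexadiene cycloadduct 15 (not isolated)
Conditions: 14 (2 equiv), toluene, 0 °C to rt; then 1 M HCl, THF, 0 °C
Reagents that add atoms: none
Why: Diels–Alder reaction and aromatisation, the benzannulation of the key step on a more reactive dienophile. The methylene terminus of the diene bonds to the alkyne carbon bearing A and the ketene acetal carbon to the carbon bearing the keto ester; hydrolysis and loss of methanol give the resorcinol. No stereocentre is formed and the benzo ring of unit B has its final substitution pattern.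

Step 13
Reactants: 16 methyl 2-(2,4-dihydroxy-6-A-phenyl)-2-oxoacetate
Product: 17 methyl 2-[4-(benzyloxy)-2-hydroxy-6-A-phenyl]-2-oxoacetate
Conditions: BnBr (1.05 equiv), K2CO3 (1.1 equiv), acetone, rt
Reagents that add atoms: benzyl bromide, BrCc1ccccc1
Why: Selective Williamson etherification: the 4-hydroxyl para to the ketone is the more acidic and is free, whereas the 2-hydroxyl is hydrogen-bonded to the ketone.

Step 14
Reactants: 17 methyl 2-[4-(benzyloxy)-2-hydroxy-6-A-phenyl]-2-oxoacetate; 18 1-(benzyloxy)-4-(chloromethyl)benzene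
Product: 19 methyl 2-{4-(benzyloxy)-2-[4-(benzyloxy)benzyloxy]-6-A-phenyl}-2-oxoacetate
Conditions: 18 (1.5 equiv), K2CO3, NaI (cat.), DMF, 60 °C
Reagents that add atoms: none
Why: Williamson etherification of the chelated phenol under more forcing conditions; the new benzylic CH2 is the future C2 of unit B and brings its 2-aryl group.

Step 15
Reactants: 19 methyl 2-{4-(benzyloxy)-2-[4-(benzyloxy)benzyloxy]-6-A-phenyl}-2-oxoacetate
Product: 21 methyl 2-{4-(benzyloxy)-2-[4-(benzyloxy)benzyloxy]-6-A-phenyl}-2-diazoacetate, via tosylhydrazone 20 (not isolated)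
Conditions: TsNHNH2, MeOH, 60 °C; then DBU, CH2Cl2, rt
Reagents that add atoms: 4-methylbenzenesulfonohydrazide, Cc1ccc(S(=O)(=O)NN)cc1
Why: Bamford–Stevens route to an aryl diazoacetate; the keto carbonyl of the keto ester is electrophilic enough to condense despite two ortho substituents, and base then expels sulfinate.

Step 16
Reactants: 21 methyl 2-{4-(benzyloxy)-2-[4-(benzyloxy)benzyloxy]-6-A-phenyl}-2-diazoacetate
Product: 22 methyl (2S,3R)-6-(benzyloxy)-2-[4-(benzyloxy)phenyl]-4-A-2,3-dihydro-1-benzofuran-3-carboxylate (cis)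
Conditions: Rh2(PTTL)4 (dirhodium tetrakis[N-phthaloyl-tert-leucinate], 2 mol%, the enantiomer that gives 22, found in a two-run screen), toluene, −60 to 0 °C
Reagents that add atoms: none
Why: Intramolecular 1,5 C–H insertion of a donor/acceptor rhodium carbene into the benzylic ether CH2, known for 2-(benzyloxy)aryl diazoacetates, where it gives the cis ring. The catalyst chooses between the two diastereotopic hydrogens and so sets C2 (S in 22); C3 is corrected in step 17. The unhindered, doubly activated methylene should be preferred over the tertiary C2–H of unit A.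

Step 17
Reactants: 22 the cis (2S,3R) ester
Product: 23 methyl (2S,3S)-6-(benzyloxy)-2-[4-(benzyloxy)phenyl]-4-A-2,3-dihydro-1-benzofuran-3-carboxylate (B–CO2Me, trans)
Conditions: NaOMe (0.3 equiv), MeOH/THF, rt
Reagents that add atoms: none
Why: Base-mediated epimerisation at C3 through the ester enolate to the stable trans isomer, as known for these cis esters; C2 is untouched because ring opening of the enolate would be a 5-endo process run in reverse.

Step 18
Reactants: 23 B–CO2Me
Product: 24 B–CHO, the (2S,3S)-3-carbaldehyde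
Conditions: i-Bu2AlH (1.15 equiv), CH2Cl2, −78 °C; MeOH, then aq. potassium sodium tartrate
Reagents that add atoms: none
Why: Partial ester reduction as in step 7; the crude aldehyde is used directly.

Step 19
Reactants: 24 B–CHO
Product: 25 B–C≡CH, the (2S,3S)-3-ethynyl compound
Conditions: dimethyl (1-diazo-2-oxopropyl)phosphonate, K2CO3, MeOH, 0 °C to rt
Reagents that add atoms: dimethyl (1-diazo-2-oxopropyl)phosphonate, COP(=O)(OC)C(=[N+]=[N-])C(C)=O
Why: Seyferth–Gilbert homologation as in step 8; the trans aldehyde is the stable epimer and the alkyne fixes C3.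

Step 20
Reactants: 26 3,5-bis(benzyloxy)benzoic acid
Product: 27 3,5-bis(benzyloxy)benzoyl chloride
Conditions: (COCl)2, DMF (cat.), CH2Cl2, 0 °C to rt
Reagents that add atoms: oxalyl chloride, O=C(Cl)C(=O)Cl
Why: Standard acid chloride formation; the crude chloride is used in step 21.

Step 21
Reactants: 25 B–C≡CH; 27 3,5-bis(benzyloxy)benzoyl chloride
Product: 28 1-[3,5-bis(benzyloxy)phenyl]-3-B-prop-2-yn-1-one
Conditions: PdCl2(PPh3)2 (2 mol%), CuI (4 mol%), Et3N, THF, rt
Reagents that add atoms: none
Why: Acyl Sonogashira coupling of a terminal alkyne with an aroyl chloride; it gives the ynone in one step under mild base, so the propargylic centre is not endangered.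

Step 22
Reactants: 28 1-[3,5-bis(benzyloxy)phenyl]-3-B-prop-2-yn-1-one; 14 1-methoxy-1,3-bis(trimethylsilyloxy)buta-1,3-diene
Product: 30 [3,5-bis(benzyloxy)phenyl](2,4-dihydroxy-6-B-phenyl)methanone, via cyclohexadiene cycloadduct 29 (not isolated)
Conditions: 14 (3 equiv), toluene, 90 °C, sealed tube; then 1 M HCl, THF, 0 °C
Reagents that add atoms: none
Why: Thermal normal-demand Diels–Alder reaction: the methylene terminus of the diene, its most nucleophilic carbon, bonds to the alkyne carbon that carries B (the beta carbon of the ynone) and the ketene acetal carbon bonds to the alpha carbon, in a concerted but asynchronous [4+2] addition that gives cyclohexa-1,4-diene 29. Dilute acid then cleaves the silyl enol ether and the mixed silyl methyl ketal, and loss of methanol aromatises the ring to resorcinol 30. The closest known reaction type is the cycloaddition of 1,1-dialkoxy- and 1-alkoxy-1-silyloxy-3-silyloxybuta-1,3-dienes with acetylenic ketones and esters followed by elimination to resorcinol derivatives; the branched propargylic carbon of 28 extends the substrate only. The one ring closed, the benzo ring of unit C, forms by intermolecular [4+2] cycloaddition, and its C4–C5 and C3a–C7a bonds are the two new bonds. No stereocentre is created, since the ketal carbon of 29 is lost on aromatisation, and the existing centres are safe because the conditions are neutral and the propargylic hydrogen is not acidic. The step needs regioselectivity, and the polarisation of both partners secures it: the aroyl group makes the beta carbon the electrophilic one, so the ketone ends on the carbon between the new hydroxyl-bearing carbon and the carbon bearing B. It also needs chemoselectivity for the ynone over the stilbene and the ketone carbonyl: the unactivated stilbene does not react with an electron-rich diene, and no Lewis acid is present to divert the diene into stepwise carbonyl addition. The hydroxyl next to the ketone is hydrogen-bonded, which allows step 23 to benzylate the other one alone.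

Step 23
Reactants: 30 [3,5-bis(benzyloxy)phenyl](2,4-dihydroxy-6-B-phenyl)methanone
Product: 31 [4-(benzyloxy)-2-hydroxy-6-B-phenyl][3,5-bis(benzyloxy)phenyl]methanone
Conditions: BnBr (1.05 equiv), K2CO3 (1.1 equiv), acetone, rt
Reagents that add atoms: benzyl bromide, BrCc1ccccc1
Why: Selective Williamson etherification of the free hydroxyl para to the ketone, as in step 13; the chelated hydroxyl does not react under these conditions.

Step 24
Reactants: 31 [4-(benzyloxy)-2-hydroxy-6-B-phenyl][3,5-bis(benzyloxy)phenyl]methanone; 18 1-(benzyloxy)-4-(chloromethyl)benzene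
Product: 32 {4-(benzyloxy)-2-[4-(benzyloxy)benzyloxy]-6-B-phenyl}[3,5-bis(benzyloxy)phenyl]methanone
Conditions: 18 (1.5 equiv), K2CO3, NaI (cat.), DMF, 70 °C
Reagents that add atoms: none
Why: Williamson etherification of the chelated phenol; the ether CH2 is the future C2 of unit C.

Step 25
Reactants: 32 {4-(benzyloxy)-2-[4-(benzyloxy)benzyloxy]-6-B-phenyl}[3,5-bis(benzyloxy)phenyl]methanone
Product: 33 the hydrazone of 32 (E/Z mixture)
Conditions: N2H4·H2O (excess), AcOH (cat.), n-BuOH, 110 °C, sealed tube, argon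
Reagents that add atoms: hydrazine hydrate, NN.O
Why: Condensation of a diaryl ketone with hydrazine; the 3,5-bis(benzyloxy)phenyl side is unhindered, and forcing conditions are chosen for the ortho-disubstituted side. Air is excluded so that no diimide forms to reduce the stilbene.

Step 26
Reactants: 33 the hydrazone of 32
Product: 35 (2S,3R)-6-(benzyloxy)-2-[4-(benzyloxy)phenyl]-3-[3,5-bis(benzyloxy)phenyl]-4-B-2,3-dihydro-1-benzofuran (unit C cis), via diaryldiazomethane 34 (not isolated)
Conditions: MnO2 (10 equiv), CH2Cl2, rt, filtered; then Rh2(R-PTAD)4 (dirhodium tetrakis[(R)-(1-adamantyl)(N-phthalimido)acetate], 1 mol%), CH2Cl2, 0 °C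
Reagents that add atoms: none
Why: Oxidation of the hydrazone to the diaryldiazomethane, then intramolecular 1,5 C–H insertion of the donor/donor rhodium carbene into the 4-(benzyloxy)benzyl ether CH2, the established enantioselective route to cis 2,3-diaryl-dihydrobenzofurans. The catalyst sets C3 of unit C (R, as in the target); C2 comes out cis and is corrected in step 27.

Step 27
Reactants: 35 the deca-O-benzyl compound with unit C cis
Product: 36 (2R,3R)-6-(benzyloxy)-2-[4-(benzyloxy)phenyl]-3-[3,5-bis(benzyloxy)phenyl]-4-B-2,3-dihydro-1-benzofuran (deca-O-benzyl target)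
Conditions: CF3CO2H (5 equiv), CH2Cl2, 0 °C, short reaction time
Reagents that add atoms: none
Why: Acid-mediated epimerisation known for cis 2-aryl-dihydrobenzofurans: the benzylic C2–O bond ionises reversibly to a cation stabilised by the 4-benzyloxyphenyl group (the ionisation that cleaves 4-alkoxybenzyl ethers) and recloses trans to the C3 substituent. C3 is untouched, and the two rings that are already trans return unchanged.

Step 28
Reactants: 36 the deca-O-benzyl target
Product: 37 the target CNP0099535.1 (decaphenol; unit A 2R,3R, unit B 2S,3S, unit C 2R,3R, E-alkene)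
Conditions: BCl3 (1 M in CH2Cl2, 30 equiv), C6HMe5 (40 equiv), CH2Cl2, −78 °C; MeOH quench at −78 °C
Reagents that add atoms: none
Why: Lewis-acid debenzylation of aryl benzyl ethers with pentamethylbenzene as a non-basic cation scavenger, a method that spares alkenes. At −78 °C the stilbene is not protonated, and any ionised furan ring recloses intramolecularly faster than the hindered scavenger can intercept it.

## Compound list

1 | (±)-naringenin | O=C1CC(c2ccc(O)cc2)Oc2cc(O)cc(O)c21 | starting material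
2 | rac-7-(benzyloxy)-2-[4-(benzyloxy)phenyl]-5-hydroxychroman-4-one | O=C1CC(c2ccc(OCc3ccccc3)cc2)Oc2cc(OCc3ccccc3)cc(O)c21 | intermediate
3 | rac-7-(benzyloxy)-2-[4-(benzyloxy)phenyl]-4-oxochroman-5-yl trifluoromethanesulfonate | O=C1CC(c2ccc(OCc3ccccc3)cc2)Oc2cc(OCc3ccccc3)cc(OS(=O)(=O)C(F)(F)F)c21 | intermediate
4 | (2R)-7-(benzyloxy)-2-[4-(benzyloxy)phenyl]-4-oxochroman-5-yl trifluoromethanesulfonate | O=C1C[C@H](c2ccc(OCc3ccccc3)cc2)Oc2cc(OCc3ccccc3)cc(OS(=O)(=O)C(F)(F)F)c21 | intermediate
5 | methyl (2R,3R)-6-(benzyloxy)-2-[4-(benzyloxy)phenyl]-4-(trifluoromethylsulfonyloxy)-2,3-dihydro-1-benzofuran-3-carboxylate | COC(=O)[C@@H]1c2c(OS(=O)(=O)C(F)(F)F)cc(OCc3ccccc3)cc2O[C@H]1c1ccc(OCc2ccccc2)cc1 | intermediate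
6 | 3,4-bis(benzyloxy)benzaldehyde | O=Cc1ccc(OCc2ccccc2)c(OCc2ccccc2)c1 | starting material
7 | 1,2-bis(benzyloxy)-4-ethenylbenzene | C=Cc1ccc(OCc2ccccc2)c(OCc2ccccc2)c1 | intermediate
8 | methyl (2R,3R)-6-(benzyloxy)-2-[4-(benzyloxy)phenyl]-4-{(E)-2-[3,4-bis(benzyloxy)phenyl]ethenyl}-2,3-dihydro-1-benzofuran-3-carboxylate (A–CO2Me) | COC(=O)[C@@H]1c2c(/C=C/c3ccc(OCc4ccccc4)c(OCc4ccccc4)c3)cc(OCc3ccccc3)cc2O[C@H]1c1ccc(OCc2ccccc2)cc1 | intermediate
9 | A–CHO, (2R,3R)-3-carbaldehyde | O=C[C@@H]1c2c(/C=C/c3ccc(OCc4ccccc4)c(OCc4ccccc4)c3)cc(OCc3ccccc3)cc2O[C@H]1c1ccc(OCc2ccccc2)cc1 | intermediate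
10 | A–C≡CH, (2R,3R)-3-ethynyl compound | C#C[C@@H]1c2c(/C=C/c3ccc(OCc4ccccc4)c(OCc4ccccc4)c3)cc(OCc3ccccc3)cc2O[C@H]1c1ccc(OCc2ccccc2)cc1 | intermediate
11 | methyl 4-A-2-oxobut-3-ynoate | COC(=O)C(=O)C#C[C@@H]1c2c(/C=C/c3ccc(OCc4ccccc4)c(OCc4ccccc4)c3)cc(OCc3ccccc3)cc2O[C@H]1c1ccc(OCc2ccccc2)cc1 | intermediate
12 | methyl acetoacetate | COC(=O)CC(C)=O | starting material
13 | methyl 3-(trimethylsilyloxy)but-2-enoate (E/Z mixture) | COC(=O)C=C(C)O[Si](C)(C)C | intermediate
14 | 1-methoxy-1,3-bis(trimethylsilyloxy)buta-1,3-diene | COC(O[Si](C)(C)C)=CC(=C)O[Si](C)(C)C | intermediate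
15 | methyl 2-[2-A-6-methoxy-4,6-bis(trimethylsilyloxy)cyclohexa-1,4-dien-1-yl]-2-oxoacetate (mixture at the ketal carbon) | COC(=O)C(=O)C1=C([C@@H]2c3c(/C=C/c4ccc(OCc5ccccc5)c(OCc5ccccc5)c4)cc(OCc4ccccc4)cc3O[C@H]2c2ccc(OCc3ccccc3)cc2)CC(O[Si](C)(C)C)=CC1(OC)O[Si](C)(C)C | intermediate
16 | methyl 2-(2,4-dihydroxy-6-A-phenyl)-2-oxoacetate | COC(=O)C(=O)c1c(O)cc(O)cc1[C@@H]1c2c(/C=C/c3ccc(OCc4ccccc4)c(OCc4ccccc4)c3)cc(OCc3ccccc3)cc2O[C@H]1c1ccc(OCc2ccccc2)cc1 | intermediate
17 | methyl 2-[4-(benzyloxy)-2-hydroxy-6-A-phenyl]-2-oxoacetate | COC(=O)C(=O)c1c(O)cc(OCc2ccccc2)cc1[C@@H]1c2c(/C=C/c3ccc(OCc4ccccc4)c(OCc4ccccc4)c3)cc(OCc3ccccc3)cc2O[C@H]1c1ccc(OCc2ccccc2)cc1 | intermediate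
18 | 1-(benzyloxy)-4-(chloromethyl)benzene | ClCc1ccc(OCc2ccccc2)cc1 | starting material
19 | methyl 2-{4-(benzyloxy)-2-[4-(benzyloxy)benzyloxy]-6-A-phenyl}-2-oxoacetate | COC(=O)C(=O)c1c(OCc2ccc(OCc3ccccc3)cc2)cc(OCc2ccccc2)cc1[C@@H]1c2c(/C=C/c3ccc(OCc4ccccc4)c(OCc4ccccc4)c3)cc(OCc3ccccc3)cc2O[C@H]1c1ccc(OCc2ccccc2)cc1 | intermediate
20 | tosylhydrazone of 19 | COC(=O)C(=NNS(=O)(=O)c1ccc(C)cc1)c1c(OCc2ccc(OCc3ccccc3)cc2)cc(OCc2ccccc2)cc1[C@@H]1c2c(/C=C/c3ccc(OCc4ccccc4)c(OCc4ccccc4)c3)cc(OCc3ccccc3)cc2O[C@H]1c1ccc(OCc2ccccc2)cc1 | intermediate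
21 | methyl 2-{4-(benzyloxy)-2-[4-(benzyloxy)benzyloxy]-6-A-phenyl}-2-diazoacetate | COC(=O)C(=[N+]=[N-])c1c(OCc2ccc(OCc3ccccc3)cc2)cc(OCc2ccccc2)cc1[C@@H]1c2c(/C=C/c3ccc(OCc4ccccc4)c(OCc4ccccc4)c3)cc(OCc3ccccc3)cc2O[C@H]1c1ccc(OCc2ccccc2)cc1 | intermediate
22 | methyl (2S,3R)-6-(benzyloxy)-2-[4-(benzyloxy)phenyl]-4-A-2,3-dihydro-1-benzofuran-3-carboxylate (cis) | O(Cc1ccccc1)c1ccc(cc1)[C@H]1Oc2cc(OCc3ccccc3)cc([C@@H]3c4c(/C=C/c5ccc(OCc6ccccc6)c(OCc6ccccc6)c5)cc(OCc5ccccc5)cc4O[C@H]3c3ccc(OCc4ccccc4)cc3)c2[C@H]1C(=O)OC | intermediate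
23 | methyl (2S,3S)-6-(benzyloxy)-2-[4-(benzyloxy)phenyl]-4-A-2,3-dihydro-1-benzofuran-3-carboxylate (B–CO2Me) | O(Cc1ccccc1)c1ccc(cc1)[C@H]1Oc2cc(OCc3ccccc3)cc([C@@H]3c4c(/C=C/c5ccc(OCc6ccccc6)c(OCc6ccccc6)c5)cc(OCc5ccccc5)cc4O[C@H]3c3ccc(OCc4ccccc4)cc3)c2[C@@H]1C(=O)OC | intermediate
24 | B–CHO, (2S,3S)-3-carbaldehyde | O(Cc1ccccc1)c1ccc(cc1)[C@H]1Oc2cc(OCc3ccccc3)cc([C@@H]3c4c(/C=C/c5ccc(OCc6ccccc6)c(OCc6ccccc6)c5)cc(OCc5ccccc5)cc4O[C@H]3c3ccc(OCc4ccccc4)cc3)c2[C@@H]1C=O | intermediate
25 | B–C≡CH, (2S,3S)-3-ethynyl compound | O(Cc1ccccc1)c1ccc(cc1)[C@H]1Oc2cc(OCc3ccccc3)cc([C@@H]3c4c(/C=C/c5ccc(OCc6ccccc6)c(OCc6ccccc6)c5)cc(OCc5ccccc5)cc4O[C@H]3c3ccc(OCc4ccccc4)cc3)c2[C@@H]1C#C | intermediate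
26 | 3,5-bis(benzyloxy)benzoic acid | OC(=O)c1cc(OCc2ccccc2)cc(OCc2ccccc2)c1 | starting material
27 | 3,5-bis(benzyloxy)benzoyl chloride | O=C(Cl)c1cc(OCc2ccccc2)cc(OCc2ccccc2)c1 | intermediate
28 | 1-[3,5-bis(benzyloxy)phenyl]-3-B-prop-2-yn-1-one | O(Cc1ccccc1)c1ccc(cc1)[C@H]1Oc2cc(OCc3ccccc3)cc([C@@H]3c4c(/C=C/c5ccc(OCc6ccccc6)c(OCc6ccccc6)c5)cc(OCc5ccccc5)cc4O[C@H]3c3ccc(OCc4ccccc4)cc3)c2[C@@H]1C#CC(=O)c1cc(OCc2ccccc2)cc(OCc2ccccc2)c1 | intermediate
29 | [3,5-bis(benzyloxy)phenyl][2-B-6-methoxy-4,6-bis(trimethylsilyloxy)cyclohexa-1,4-dien-1-yl]methanone (mixture at the ketal carbon) | O(Cc1ccccc1)c1ccc(cc1)[C@H]1Oc2cc(OCc3ccccc3)cc([C@@H]3c4c(/C=C/c5ccc(OCc6ccccc6)c(OCc6ccccc6)c5)cc(OCc5ccccc5)cc4O[C@H]3c3ccc(OCc4ccccc4)cc3)c2[C@@H]1C1=C(C(=O)c2cc(OCc3ccccc3)cc(OCc3ccccc3)c2)C(OC)(O[Si](C)(C)C)C=C(O[Si](C)(C)C)C1 | intermediate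
30 | [3,5-bis(benzyloxy)phenyl](2,4-dihydroxy-6-B-phenyl)methanone | O(Cc1ccccc1)c1ccc(cc1)[C@H]1Oc2cc(OCc3ccccc3)cc([C@@H]3c4c(/C=C/c5ccc(OCc6ccccc6)c(OCc6ccccc6)c5)cc(OCc5ccccc5)cc4O[C@H]3c3ccc(OCc4ccccc4)cc3)c2[C@@H]1c1cc(O)cc(O)c1C(=O)c1cc(OCc2ccccc2)cc(OCc2ccccc2)c1 | intermediate
31 | [4-(benzyloxy)-2-hydroxy-6-B-phenyl][3,5-bis(benzyloxy)phenyl]methanone | O(Cc1ccccc1)c1ccc(cc1)[C@H]1Oc2cc(OCc3ccccc3)cc([C@@H]3c4c(/C=C/c5ccc(OCc6ccccc6)c(OCc6ccccc6)c5)cc(OCc5ccccc5)cc4O[C@H]3c3ccc(OCc4ccccc4)cc3)c2[C@@H]1c1cc(OCc2ccccc2)cc(O)c1C(=O)c1cc(OCc2ccccc2)cc(OCc2ccccc2)c1 | intermediate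
32 | {4-(benzyloxy)-2-[4-(benzyloxy)benzyloxy]-6-B-phenyl}[3,5-bis(benzyloxy)phenyl]methanone | O(Cc1ccccc1)c1ccc(cc1)[C@H]1Oc2cc(OCc3ccccc3)cc([C@@H]3c4c(/C=C/c5ccc(OCc6ccccc6)c(OCc6ccccc6)c5)cc(OCc5ccccc5)cc4O[C@H]3c3ccc(OCc4ccccc4)cc3)c2[C@@H]1c1cc(OCc2ccccc2)cc(OCc2ccc(OCc3ccccc3)cc2)c1C(=O)c1cc(OCc2ccccc2)cc(OCc2ccccc2)c1 | intermediate
33 | hydrazone of 32 (E/Z mixture) | O(Cc1ccccc1)c1ccc(cc1)[C@H]1Oc2cc(OCc3ccccc3)cc([C@@H]3c4c(/C=C/c5ccc(OCc6ccccc6)c(OCc6ccccc6)c5)cc(OCc5ccccc5)cc4O[C@H]3c3ccc(OCc4ccccc4)cc3)c2[C@@H]1c1cc(OCc2ccccc2)cc(OCc2ccc(OCc3ccccc3)cc2)c1C(=NN)c1cc(OCc2ccccc2)cc(OCc2ccccc2)c1 | intermediate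
34 | diaryldiazomethane from 33 | O(Cc1ccccc1)c1ccc(cc1)[C@H]1Oc2cc(OCc3ccccc3)cc([C@@H]3c4c(/C=C/c5ccc(OCc6ccccc6)c(OCc6ccccc6)c5)cc(OCc5ccccc5)cc4O[C@H]3c3ccc(OCc4ccccc4)cc3)c2[C@@H]1c1cc(OCc2ccccc2)cc(OCc2ccc(OCc3ccccc3)cc2)c1C(=[N+]=[N-])c1cc(OCc2ccccc2)cc(OCc2ccccc2)c1 | intermediate
35 | (2S,3R)-6-(benzyloxy)-2-[4-(benzyloxy)phenyl]-3-[3,5-bis(benzyloxy)phenyl]-4-B-2,3-dihydro-1-benzofuran (unit C cis) | O(Cc1ccccc1)c1ccc(cc1)[C@H]1Oc2cc(OCc3ccccc3)cc([C@@H]3c4c(/C=C/c5ccc(OCc6ccccc6)c(OCc6ccccc6)c5)cc(OCc5ccccc5)cc4O[C@H]3c3ccc(OCc4ccccc4)cc3)c2[C@@H]1c1cc(OCc2ccccc2)cc2c1[C@@H](c1cc(OCc3ccccc3)cc(OCc3ccccc3)c1)[C@@H](c1ccc(OCc3ccccc3)cc1)O2 | intermediate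
36 | (2R,3R)-6-(benzyloxy)-2-[4-(benzyloxy)phenyl]-3-[3,5-bis(benzyloxy)phenyl]-4-B-2,3-dihydro-1-benzofuran (deca-O-benzyl target) | O(Cc1ccccc1)c1ccc(cc1)[C@H]1Oc2cc(OCc3ccccc3)cc([C@@H]3c4c(/C=C/c5ccc(OCc6ccccc6)c(OCc6ccccc6)c5)cc(OCc5ccccc5)cc4O[C@H]3c3ccc(OCc4ccccc4)cc3)c2[C@@H]1c1cc(OCc2ccccc2)cc2c1[C@@H](c1cc(OCc3ccccc3)cc(OCc3ccccc3)c1)[C@H](c1ccc(OCc3ccccc3)cc1)O2 | intermediate
37 | CNP0099535.1, the decaphenol of 36 | Oc1ccc([C@H]2Oc3cc(O)cc([C@@H]4c5c(/C=C/c6ccc(O)c(O)c6)cc(O)cc5O[C@H]4c4ccc(O)cc4)c3[C@@H]2c2cc(O)cc3c2[C@@H](c2cc(O)cc(O)c2)[C@H](c2ccc(O)cc2)O3)cc1 | target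

## Step count and risks

Total step count: 28. Longest linear sequence: 24 steps from naringenin (steps 1–4, 6–9, 12–19, 21–28); steps 5, 10–11 and 20 are side branches.

**Step 22 (key step).** The most likely failure is slow cycloaddition at the alkyne carbon that carries the branched unit B, so that the diene is lost to silyl migration or hydrolysis first, or the reaction stops at an open-chain conjugate adduct. The fallback runs the benzannulation on a smaller, more strongly activated dienophile and builds the ketone afterwards. Alkyne 25 is formylated (n-BuLi, then DMF) to the ynal F1. With diene 14 this gives the cycloadduct F2 and, after the acid work-up of step 22, the resorcinol aldehyde F3. Selective benzylation as in step 23 gives the aldehyde F4. Addition of excess 3,5-bis(benzyloxy)phenylmagnesium bromide, the usual addition to a salicylaldehyde, gives the carbinol F5. MnO2 oxidises F5 to ketone 31, where the route is rejoined.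

**Step 16.** The most likely failure is insertion with the wrong sense at the ether methylene because the neighbouring stereocentres of unit A oppose the catalyst; competing insertion at the C2–H of unit A is the second concern. The fallback adds an ester auxiliary to reinforce the catalyst. Keto ester 19 is saponified (LiOH) to the keto acid F6 and esterified with (R)-pantolactone (dicyclohexylcarbodiimide, 4-dimethylaminopyridine) to the pantolactonyl keto ester F7. As in step 15, F7 is converted via the tosylhydrazone F8 into the diazo ester F9. Insertion with the dirhodium carboxylate that forms the matched pair with the auxiliary gives the cis ester F10; double stereodifferentiation with such ester auxiliaries is established for aryl diazoacetate insertions. NaOMe in MeOH then epimerises C3 and exchanges the auxiliary for methyl, returning to 23.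

**Step 25.** The most likely failure is incomplete condensation of hydrazine with a ketone whose aryl ring has two ortho substituents. The fallback forms the C=N bond by silyl transfer instead of dehydration. Ketone 32 with 1,2-bis(tert-butyldimethylsilyl)hydrazine and catalytic Sc(OTf)3 gives the N-silyl hydrazone F11. (Difluoroiodo)benzene with 2-chloropyridine oxidises F11 directly to diazo compound 34, which enters step 26 at the catalyst addition and so returns to 35.

**Step 27.** The most likely failure is that unit A also ionises under acid and its cation is captured by the neighbouring styryl double bond, or that the alkene is protonated and attacked by C5 of unit B, before unit C has equilibrated. The fallback reverses the last two operations. Compound 35 is debenzylated under the conditions of step 28 to the decaphenol F12, which has unit C cis. With the 4-hydroxyphenyl group free, the C2–O bond opens through a neutral p-quinone methide and needs only dilute acid (HCl in MeOH, rt), conditions that free-phenol 4-styryl-dihydrobenzofurans tolerate. Reclosure trans gives 37.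

**Step 19.** The most likely failure is epimerisation or beta-elimination of the hindered alpha-aryl aldehyde in basic methanol before it is homologated. The fallback is the Corey–Fuchs sequence, whose first stage is neutral. Aldehyde 24 with CBr4 and PPh3 gives the dibromoalkene F13, and n-BuLi (2.1 equiv, THF, −78 °C) converts F13 into alkyne 25.

## Further compounds

F1 | step 22 | 3-B-prop-2-ynal | O(Cc1ccccc1)c1ccc(cc1)[C@H]1Oc2cc(OCc3ccccc3)cc([C@@H]3c4c(/C=C/c5ccc(OCc6ccccc6)c(OCc6ccccc6)c5)cc(OCc5ccccc5)cc4O[C@H]3c3ccc(OCc4ccccc4)cc3)c2[C@@H]1C#CC=O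
F2 | step 22 | 2-B-6-methoxy-4,6-bis(trimethylsilyloxy)cyclohexa-1,4-diene-1-carbaldehyde | O(Cc1ccccc1)c1ccc(cc1)[C@H]1Oc2cc(OCc3ccccc3)cc([C@@H]3c4c(/C=C/c5ccc(OCc6ccccc6)c(OCc6ccccc6)c5)cc(OCc5ccccc5)cc4O[C@H]3c3ccc(OCc4ccccc4)cc3)c2[C@@H]1C1=C(C=O)C(OC)(O[Si](C)(C)C)C=C(O[Si](C)(C)C)C1
F3 | step 22 | 2,4-dihydroxy-6-B-benzaldehyde | O(Cc1ccccc1)c1ccc(cc1)[C@H]1Oc2cc(OCc3ccccc3)cc([C@@H]3c4c(/C=C/c5ccc(OCc6ccccc6)c(OCc6ccccc6)c5)cc(OCc5ccccc5)cc4O[C@H]3c3ccc(OCc4ccccc4)cc3)c2[C@@H]1c1cc(O)cc(O)c1C=O
F4 | step 22 | 4-(benzyloxy)-2-hydroxy-6-B-benzaldehyde | O(Cc1ccccc1)c1ccc(cc1)[C@H]1Oc2cc(OCc3ccccc3)cc([C@@H]3c4c(/C=C/c5ccc(OCc6ccccc6)c(OCc6ccccc6)c5)cc(OCc5ccccc5)cc4O[C@H]3c3ccc(OCc4ccccc4)cc3)c2[C@@H]1c1cc(OCc2ccccc2)cc(O)c1C=O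
F5 | step 22 | [4-(benzyloxy)-2-hydroxy-6-B-phenyl][3,5-bis(benzyloxy)phenyl]methanol (mixture at the carbinol carbon) | O(Cc1ccccc1)c1ccc(cc1)[C@H]1Oc2cc(OCc3ccccc3)cc([C@@H]3c4c(/C=C/c5ccc(OCc6ccccc6)c(OCc6ccccc6)c5)cc(OCc5ccccc5)cc4O[C@H]3c3ccc(OCc4ccccc4)cc3)c2[C@@H]1c1cc(OCc2ccccc2)cc(O)c1C(O)c1cc(OCc2ccccc2)cc(OCc2ccccc2)c1
F6 | step 16 | 2-{4-(benzyloxy)-2-[4-(benzyloxy)benzyloxy]-6-A-phenyl}-2-oxoacetic acid | OC(=O)C(=O)c1c(OCc2ccc(OCc3ccccc3)cc2)cc(OCc2ccccc2)cc1[C@@H]1c2c(/C=C/c3ccc(OCc4ccccc4)c(OCc4ccccc4)c3)cc(OCc3ccccc3)cc2O[C@H]1c1ccc(OCc2ccccc2)cc1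
F7 | step 16 | (3R)-4,4-dimethyl-2-oxooxolan-3-yl 2-{4-(benzyloxy)-2-[4-(benzyloxy)benzyloxy]-6-A-phenyl}-2-oxoacetate | CC1(C)COC(=O)[C@@H]1OC(=O)C(=O)c1c(OCc2ccc(OCc3ccccc3)cc2)cc(OCc2ccccc2)cc1[C@@H]1c2c(/C=C/c3ccc(OCc4ccccc4)c(OCc4ccccc4)c3)cc(OCc3ccccc3)cc2O[C@H]1c1ccc(OCc2ccccc2)cc1
F8 | step 16 | tosylhydrazone of F7 | CC1(C)COC(=O)[C@@H]1OC(=O)C(=NNS(=O)(=O)c1ccc(C)cc1)c1c(OCc2ccc(OCc3ccccc3)cc2)cc(OCc2ccccc2)cc1[C@@H]1c2c(/C=C/c3ccc(OCc4ccccc4)c(OCc4ccccc4)c3)cc(OCc3ccccc3)cc2O[C@H]1c1ccc(OCc2ccccc2)cc1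
F9 | step 16 | (3R)-4,4-dimethyl-2-oxooxolan-3-yl 2-{4-(benzyloxy)-2-[4-(benzyloxy)benzyloxy]-6-A-phenyl}-2-diazoacetate | CC1(C)COC(=O)[C@@H]1OC(=O)C(=[N+]=[N-])c1c(OCc2ccc(OCc3ccccc3)cc2)cc(OCc2ccccc2)cc1[C@@H]1c2c(/C=C/c3ccc(OCc4ccccc4)c(OCc4ccccc4)c3)cc(OCc3ccccc3)cc2O[C@H]1c1ccc(OCc2ccccc2)cc1
F10 | step 16 | (3R)-4,4-dimethyl-2-oxooxolan-3-yl (2S,3R)-6-(benzyloxy)-2-[4-(benzyloxy)phenyl]-4-A-2,3-dihydro-1-benzofuran-3-carboxylate (cis) | O(Cc1ccccc1)c1ccc(cc1)[C@H]1Oc2cc(OCc3ccccc3)cc([C@@H]3c4c(/C=C/c5ccc(OCc6ccccc6)c(OCc6ccccc6)c5)cc(OCc5ccccc5)cc4O[C@H]3c3ccc(OCc4ccccc4)cc3)c2[C@H]1C(=O)O[C@H]1C(=O)OCC1(C)C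
F11 | step 25 | N-(tert-butyldimethylsilyl)hydrazone of 32 | O(Cc1ccccc1)c1ccc(cc1)[C@H]1Oc2cc(OCc3ccccc3)cc([C@@H]3c4c(/C=C/c5ccc(OCc6ccccc6)c(OCc6ccccc6)c5)cc(OCc5ccccc5)cc4O[C@H]3c3ccc(OCc4ccccc4)cc3)c2[C@@H]1c1cc(OCc2ccccc2)cc(OCc2ccc(OCc3ccccc3)cc2)c1C(=NN[Si](C)(C)C(C)(C)C)c1cc(OCc2ccccc2)cc(OCc2ccccc2)c1
F12 | step 27 | decaphenol with unit C cis (2S,3R), the C2 epimer of 37 in unit C | Oc1ccc([C@H]2Oc3cc(O)cc([C@@H]4c5c(/C=C/c6ccc(O)c(O)c6)cc(O)cc5O[C@H]4c4ccc(O)cc4)c3[C@@H]2c2cc(O)cc3c2[C@@H](c2cc(O)cc(O)c2)[C@@H](c2ccc(O)cc2)O3)cc1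
F13 | step 19 | (2S,3S)-3-(2,2-dibromoethenyl) analogue of 25 (B–CH=CBr2) | O(Cc1ccccc1)c1ccc(cc1)[C@H]1Oc2cc(OCc3ccccc3)cc([C@@H]3c4c(/C=C/c5ccc(OCc6ccccc6)c(OCc6ccccc6)c5)cc(OCc5ccccc5)cc4O[C@H]3c3ccc(OCc4ccccc4)cc3)c2[C@@H]1C=C(Br)Br
A1 | alternative 1 | methyl (2R,3R)-6-methoxy-2-(4-methoxyphenyl)-4-(trifluoromethylsulfonyloxy)-2,3-dihydro-1-benzofuran-3-carboxylate | COC(=O)[C@@H]1c2c(OS(=O)(=O)C(F)(F)F)cc(OC)cc2O[C@H]1c1ccc(OC)cc1
A2 | alternative 2 | octa-O-methyl tris-dihydrobenzofuran with both outer rings cis and a triisopropylsilyloxymethyl group at C4 of unit A | COc1ccc([C@H]2Oc3cc(OC)cc([C@@H]4c5c(CO[Si](C(C)C)(C(C)C)C(C)C)cc(OC)cc5O[C@@H]4c4ccc(OC)cc4)c3[C@@H]2c2cc(OC)cc3c2[C@@H](c2cc(OC)cc(OC)c2)[C@@H](c2ccc(OC)cc2)O3)cc1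
A3 | alternative 3 | octa-O-methyl all-trans tris-dihydrobenzofuran with chloride at C4 of unit A | COc1ccc([C@H]2Oc3cc(OC)cc([C@@H]4c5c(Cl)cc(OC)cc5O[C@H]4c4ccc(OC)cc4)c3[C@@H]2c2cc(OC)cc3c2[C@@H](c2cc(OC)cc(OC)c2)[C@H](c2ccc(OC)cc2)O3)cc1
A4 | alternative 3 | 4-bromoanisole | COc1ccc(Br)cc1
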